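Assumption: the SMILES is read as (2R,3S,3aS,5R), with aryl, C3‑Me, C3a‑allyl and C5‑OMe all on one face. Benzofuran numbering (O1, C2, C3, C3a, C4–C7, C7a) is used throughout.

## Retrosynthetic overview
1. C5 is set last, by kinetic protonation of the α′‑enolate on the face opposite the allyl group.
2. The six‑membered ring (C3a–C4 and C7–C7a bonds, quaternary C3a) comes from annulating an α‑allyl‑γ‑lactone with 3‑methoxybut‑3‑en‑2‑one.
3. The C2–aryl bond is the key convergent bond. It forms by cathodic Ni/Cr coupling of an aryl iodide with an α‑methyl aldehyde, where Felkin control gives the 2,3‑cis relationship.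
4. The C3–C3a bond comes from SN2 inversion of ethyl L‑lactate triflate by a pentenoate enolate. C3 is the only bought stereocentre and relays to C2, C3a and C5.
5. Ring order: the five‑membered O‑ring forms first (as a lactone), then the cyclohexenone. The lactone is opened and re‑closed as the vinylogous ester.

## Route

**Step 1**
Reactants: 1, ethyl (S)‑lactate
Product: 2, ethyl (2S)‑2‑(trifluoromethylsulfonyloxy)propanoate
Conditions: Tf2O, 2,6‑lutidine, CH2Cl2, −78 → 0 °C; short silica plug
Reagents that add atoms: triflic anhydride, O=S(=O)(OS(=O)(=O)C(F)(F)F)C(F)(F)F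
Why: O‑sulfonylation does not touch the C–O stereocentre, so the (S) configuration is retained.

**Step 2**
Reactants: 2, the triflate; 3, tert‑butyl pent‑4‑enoate
Product: 4, 4‑tert‑butyl 1‑ethyl (2S)‑2‑methyl‑3‑allylbutanedioate (C3 fixed; future C3a is an inconsequential epimer mixture)
Conditions: 3, LDA, THF, −78 °C; then 2, DMPU, −78 → −40 °C
Reagents that add atoms: tert‑butyl pent‑4‑enoate (3), C=CCCC(=O)OC(C)(C)C
Why: SN2 displacement of an α‑triflyloxy ester by an ester enolate proceeds with clean inversion, turning the bought C–O centre into the (3S) C–C centre.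

**Step 3**
Reactants: 4, the diester
Product: 5, tert‑butyl 2‑[(2S)‑1‑oxopropan‑2‑yl]pent‑4‑enoate
Conditions: DIBAL‑H (1.05 equiv), CH2Cl2, −78 °C; Rochelle salt; used crude
Reagents that add atoms: none
Why: Partial DIBAL reduction takes the ethyl ester to the aldehyde through a stable Al‑hemiacetal, the tert‑butyl ester is inert, and cold non‑basic handling preserves C3.

**Step 4 (electrochemical key step)**
Reactants: 5, the aldehyde; 6, 5‑iodo‑1,2,3‑trimethoxybenzene
Product: 7, (4S,5R)‑3‑allyl‑4‑methyl‑5‑(3,4,5‑trimethoxyphenyl)oxolan‑2‑one (4,5‑cis; C3 of the lactone, i.e. future C3a, is an epimer mixture)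
Conditions: 6 (1.5 equiv), CrCl3 (15 mol %), NiBr2·bpy (5 mol %), TMSCl (2 equiv), n‑Bu4NBF4, DMF, undivided cell, Al(+)|Ni foam(−), constant current, ca. 2.5 F/mol, rt; then TBAF, THF, 0 °C → rt
Reagents that add atoms: 5‑iodo‑1,2,3‑trimethoxybenzene (6), COc1cc(I)cc(OC)c1OC
Why: In this electrochemical Nozaki–Hiyama–Kishi arylation the non‑basic aryl–Cr(III) adds only to the aldehyde. Felkin–Anh control (L = CH(allyl)CO2tBu, M = Me; DMF suppresses chelation) gives the syn alcohol with (2R) configuration, estimated dr about 4–5:1. The fluoride‑released alkoxide then lactonises with retention under base, which avoids benzylic ionisation, and the minor trans lactones are removed by chromatography.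

**Step 5**
Reactants: 8, 3,3‑dimethoxybutan‑2‑one
Product: 9, 3‑methoxybut‑3‑en‑2‑one
Conditions: p‑TsOH (1 mol %), neat, ca. 130 °C, distil off MeOH then product; use fresh
Reagents that add atoms: none
Why: Acid‑catalysed loss of MeOH from a ketal gives the enol ether, the same reaction type as 2,2‑dimethoxypropane → 2‑methoxypropene.

**Step 6 (new annulation)**
Reactants: 7, the lactone; 9, the methoxy enone
Product: 10, (2R,3S,3aS)‑3a‑allyl‑5‑methoxy‑3‑methyl‑2‑(3,4,5‑trimethoxyphenyl)‑3,3a,4,5‑tetrahydro‑1‑benzofuran‑6(2H)‑one, C5 epimer mixture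
Conditions: LDA, THF, −78 °C; 9 (slow addition), −78 → −30 °C; then KOt‑Bu (2.5 equiv), t‑BuOH/THF, 0 °C → rt; AcOH quench; PPTS (10 mol %), 4 Å MS, CH2Cl2, rt
Reagents that add atoms: 3‑methoxybut‑3‑en‑2‑one (9), C=C(OC)C(C)=O
Why: Proposed new method: a one‑pot Michael–Dieckmann–recyclisation of a γ‑lactone with a 2‑alkoxy vinyl ketone.
- **Michael addition.** The planar α‑allyl lactone enolate adds 1,4 on the face anti to the cis Me/aryl pair. This fixes (3aS) with allyl cis to Me. Any 1,2‑adduct reverts under KOt‑Bu.
- **Ring closure.** Proton shuffling gives the CH3‑side enolate, which attacks the lactone carbonyl (6‑exo) and expels the tethered benzylic alkoxide. Irreversible β‑diketonate formation is the thermodynamic sink.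
- **Recyclisation.** Mild acid lets the C2–OH recapture C7a (hemiketal, then loss of water). No benzylic C–O bond is broken, so C2 is retained.
- **Closest known reaction types.** Michael–Claisen synthesis of cyclohexane‑1,3‑diones, and the base‑induced enol‑lactone → 1,3‑dione rearrangement.

**Step 7**
Reactants: 10, the C5 epimer mixture
Product: 11, target, (2R,3S,3aS,5R)
Conditions: LiHMDS (1.2 equiv), THF, −78 °C; then 2,6‑di‑tert‑butyl‑4‑methylphenol in THF, −78 °C; pH 7 buffer; neutral silica
Reagents that add atoms: none
Why: Kinetic (contra‑thermodynamic) protonation. C5 is the only enolisable site because C3a is quaternary, and the bulky phenol can only reach the face opposite the pseudo‑axial allyl, Me and aryl groups. H therefore enters anti and the OMe ends up cis to allyl (5R), converging both epimers.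

## Compound list
| No. | Name | SMILES | Role |
|---|---|---|---|
| 1 | ethyl (S)‑lactate | C[C@H](O)C(=O)OCC | starting material |
| 2 | ethyl (2S)‑2‑(triflyloxy)propanoate | C[C@H](OS(=O)(=O)C(F)(F)F)C(=O)OCC | intermediate |
| 3 | tert‑butyl pent‑4‑enoate | C=CCCC(=O)OC(C)(C)C | starting material |
| 4 | 4‑tert‑butyl 1‑ethyl (2S)‑2‑methyl‑3‑allylbutanedioate | C[C@@H](C(CC=C)C(=O)OC(C)(C)C)C(=O)OCC | intermediate |
| 5 | tert‑butyl 2‑[(2S)‑1‑oxopropan‑2‑yl]pent‑4‑enoate | C[C@@H](C(CC=C)C(=O)OC(C)(C)C)C=O | intermediate |
| 6 | 5‑iodo‑1,2,3‑trimethoxybenzene | COc1cc(I)cc(OC)c1OC | starting material |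
| 7 | (4S,5R)‑3‑allyl‑4‑methyl‑5‑(3,4,5‑trimethoxyphenyl)oxolan‑2‑one | C=CCC1C(=O)O[C@@H](c2cc(OC)c(OC)c(OC)c2)[C@H]1C | intermediate |
| 8 | 3,3‑dimethoxybutan‑2‑one | CC(=O)C(C)(OC)OC | starting material |
| 9 | 3‑methoxybut‑3‑en‑2‑one | C=C(OC)C(C)=O | intermediate |
| 10 | (2R,3S,3aS)‑bicyclic vinylogous ester, C5 epimers | C=CC[C@@]12CC(OC)C(=O)C=C1O[C@@H](c1cc(OC)c(OC)c(OC)c1)[C@H]2C | intermediate |
| 11 | target | C=CC[C@@]12C[C@@H](OC)C(=O)C=C1O[C@@H](c1cc(OC)c(OC)c(OC)c1)[C@H]2C | target |

## Step count
Total steps: 7. Longest linear sequence: 6 (1 → 2 → 4 → 5 → 7 → 10 → 11).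

## Steps most likely to fail
1. **Step 6 (proposed new annulation).**
   - Risks: proton transfer to or polymerisation of 9, and a sluggish Dieckmann closure at the neopentyl lactone carbonyl.
   - Fallback (known chemistry, discrete steps): convert 7 to its TMS ketene acetal and run a TiCl4 Mukaiyama–Michael addition to 9. Isolate the keto‑lactone, then carry out a separate KOt‑Bu Dieckmann condensation and a PPTS cyclodehydration.
2. **Step 4 (electrochemical NHK).**
   - Risks: modest Felkin dr and slow turnover with the electron‑rich aryl iodide.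
   - Fallback: set C2 by hydride plus inversion instead of arylating the aldehyde. Add ArLi to the ethyl ester of 4 to give the aryl ketone, then reduce with L‑Selectride (Felkin, anti alcohol). Hydrolyse any trans lactone formed with LiOH to the hydroxy acid and close it by Mitsunobu lactonisation with inversion to cis‑7. Acid is avoided once the benzylic alcohol is present.
3. **Step 7 (C5 kinetic protonation).**
   - Risks: competing axial protonation, and re‑epimerisation to the presumed more stable equatorial‑OMe epimer.
   - Fallback: drop kinetic control. Separate 11 from its 5‑epimer by HPLC on neutral phase, and recycle the 5‑epimer by DBU equilibration followed by re‑separation.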